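**Retrosynthetic overview**
1. Ring B (cyclopentanone) is closed last: the C8–C9 bond comes from an intramolecular Kulinkovich cyclopropanation of an ester arm onto a vinyl group, followed by base opening of the cyclopropanol and equilibration of C7 and C9.
2. Ring A (cyclohexene) and both adjacent quaternary carbons C1 and C6 are made in one step by a ring-contracting Ireland–Claisen rearrangement of a six-membered allylic lactone through an enforced boat, not by a Diels–Alder reaction.
3. The triene is built on the lactone carbinol carbon from a propynyl group by syn-hydroboration and Suzuki coupling with a dienyl iodide made by carbocupration.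
4. The lactone (C3, C4, C5) comes from a chiral-diol-catalysed crotylboration of pent-3-yn-2-one with a glutarate-bearing (E)-allylboronate, then a desymmetrising lactonisation.
5. Order of ring formation: temporary lactone, then ring A, then ring B.

Assumption: target atom labels are kept for all intermediates: C1 (ring carbon with methyl and dienyl), C2=C3 (ring alkene, methyl on C3), C4 and C5 (ring-fusion CH), C6 (ring carbon with ethyl and CO2H), C7 (CHEt), C8 (C=O), C9 (CHMe), C10 (carboxyl carbon).

**Step 1**
Reactants: 1 dimethyl glutaconate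
Product: 2 dimethyl 3-ethenylpentanedioate
Conditions: CH2=CHMgBr (1.3 equiv), CuBr·SMe2 (10 mol %), THF, −78 → −30 °C; H2O
Reagents that add atoms: vinylmagnesium bromide, C=C[Mg]Br
Why: Copper-catalysed conjugate (Michael) addition of the vinyl group to the β-carbon of the unsaturated diester is faster at low temperature than deprotonation of the acidic CH2, and no stereocentre is formed.

**Step 2**
Reactants: 2 dimethyl 3-ethenylpentanedioate; 3 allylboronic acid pinacol ester
Product: 4 dimethyl 3-[(E)-3-(pinacolboryl)prop-1-enyl]pentanedioate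
Conditions: second-generation Grubbs catalyst (5 mol %), 3 (3 equiv), CH2Cl2, 40 °C
Reagents that add atoms: none
Why: Olefin cross-metathesis of an α-branched terminal alkene with an allylboronate gives the (E)-γ-substituted allylboronate, the branched allylic carbon favouring the E isomer.

**Step 3**
Reactants: 5 (E)-cinnamaldehyde
Product: 6 (E)-but-1-en-3-ynylbenzene
Conditions: dimethyl (1-diazo-2-oxopropyl)phosphonate (1.2 equiv), K2CO3 (2 equiv), MeOH, 23 °C
Reagents that add atoms: dimethyl (1-diazo-2-oxopropyl)phosphonate, COP(=O)(OC)C(=[N+]=[N-])C(C)=O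
Why: Seyferth–Gilbert homologation in its Ohira–Bestmann form converts the enal into the terminal enyne under mild base without touching the (E)-styryl alkene.

**Step 4**
Reactants: 6 (E)-but-1-en-3-ynylbenzene
Product: 8 [(1E,3E)-3-ethyl-4-iodobuta-1,3-dienyl]benzene, via dienylcopper 7 (not isolated)
Conditions: EtMgBr and CuBr·SMe2 (1.1 equiv each), Et2O/Me2S, −45 °C; 6, −25 °C; I2, THF, −50 → 0 °C
Reagents that add atoms: ethylmagnesium bromide, CC[Mg]Br; iodine, II
Why: Normant carbocupration adds ethyl and copper syn across the terminal alkyne (ethyl to the internal carbon), and iodinolysis with retention gives the iodide with iodine cis to ethyl and trans to styryl.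

**Step 5**
Reactants: 4 dimethyl 3-[(E)-3-(pinacolboryl)prop-1-enyl]pentanedioate; 9 pent-3-yn-2-one
Product: 12 methyl 2-[(2S,3S,4R)-3-ethenyl-2-methyl-6-oxo-2-(prop-1-ynyl)oxan-4-yl]acetate, via borate ester 10 (not isolated), via hydroxy diester 11 (not isolated)
Conditions: 3,3′-dibromo-1,1′-bi-2-naphthol (15 mol %, whichever enantiomer leads to the 3S,4S borate ester 10), t-BuOH (2 equiv), toluene, 23 °C, 48 h; aq. NaHCO3; crude in THF, NaH (10 mol %), 0 → 23 °C
Reagents that add atoms: none
Why: Chiral-diol-catalysed ketone crotylboration through a closed chair (glutarate-bearing carbon and ketone methyl equatorial, rod-like propynyl axial) sets C3 and C4 with methyl cis to vinyl and the diol choosing the ketone face, and the alkoxide-catalysed, reversible lactonisation onto one of the two equivalent ester arms then sets C5 trans to the vinyl group because the cis lactone would place the arm syn-diaxial to the C3 methyl.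

**Step 6**
Reactants: 12 lactone
Product: 13 methyl 2-[3-ethenyl-5-ethyl-2-methyl-6-oxo-2-(prop-1-ynyl)oxan-4-yl]butanoate (C3, C4, C5 as in 12; epimer mixture at C6 and C7)
Conditions: LiN(iPr)2 (2.3 equiv), THF/DMPU, −78 °C; EtI (4 equiv), −78 → −40 °C
Reagents that add atoms: iodoethane, CCI
Why: Double enolate alkylation ethylates the lactone α-carbon (C6) and the ester α-carbon (C7), and neither new centre needs control because C6 becomes trigonal in step 9 and C7 is equilibrated in step 11.

**Step 7**
Reactants: 13 bis-ethylated lactone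
Product: 14 alkenylboronate: as 13 with (Z)-2-(pinacolboryl)prop-1-enyl in place of propynyl (boron trans to C3)
Conditions: CuCl (5 mol %), Xantphos (6 mol %), NaOtBu (10 mol %), B2pin2 (1.1 equiv), MeOH (2 equiv), THF, 23 °C
Reagents that add atoms: bis(pinacolato)diboron, CC1(C)OB(OC1(C)C)B1OC(C)(C)C(C)(C)O1
Why: Copper-catalysed alkyne hydroboration (syn borylcupration then protonation) puts boron on the alkyne carbon remote from the oxygen-bearing quaternary centre, leaving the C1 methyl cis to C3, and leaves the unactivated vinyl group alone.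

**Step 8**
Reactants: 14 alkenylboronate; 8 dienyl iodide
Product: 15 triene lactone: as 13 with (1E,3E,5E)-4-ethyl-2-methyl-6-phenylhexa-1,3,5-trienyl on C3
Conditions: Pd(PPh3)4 (5 mol %), K3PO4 (3 equiv), THF/H2O (5:1), 40 °C
Reagents that add atoms: none
Why: Suzuki–Miyaura coupling joins the two alkenyl partners with retention at both, oxidative addition into the alkenyl iodide being much faster than ionisation of the hindered tertiary allylic lactone by zerovalent palladium.

**Step 9**
Reactants: 15 triene lactone
Product: 18 cyclohexene acid (ring A with C1, C4, C5, C6 as in the target; vinyl on C4, CH(Et)CO2Me on C5), via bis(silyl ketene acetal) 16 (not isolated), via silyl ester 17 (not isolated)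
Conditions: LiN(iPr)2 (3 equiv), Me3SiCl/Et3N, THF/DMPU, −78 → 23 °C, then 65 °C; 1 M HCl
Reagents that add atoms: none
Why: Ireland–Claisen rearrangement in its lactone ring-contraction form can only proceed through a boat in which the alkenyl group on the upper face of C3 bonds C1 to C6, so the C3–O stereocentre is transferred to both quaternary carbons, the (E)-alkene placing the C1 methyl cis to the C6 ethyl and the dienyl cis to the carboxyl.

**Step 10**
Reactants: 18 cyclohexene acid
Product: 19 cyclopropanol (C8 carbinol bonded to C7, C9 and a CH2 that bridges C8 and C9; ring fusion trans)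
Conditions: ClTi(OiPr)3 (1.5 equiv), c-C6H11MgCl (5 equiv), THF, 0 → 23 °C; H2O
Reagents that add atoms: none
Why: Intramolecular Kulinkovich cyclopropanation engages the only monosubstituted alkene and the neighbouring methyl ester (the hindered carboxylate is inert), closing the C8–C9 bond of the five-membered ring between the two trans arms, and the cyclopropanol centres need no control.

**Step 11**
Reactants: 19 cyclopropanol
Product: 20 target acid
Conditions: KOH (3 equiv), MeOH/H2O, 23 → 50 °C; 1 M HCl
Reagents that add atoms: none
Why: Base-induced cyclopropanol (homoenolate) ring opening cleaves the bond to the CH2 carbon to give the 2-methylcyclopentanone, and the same base equilibrates C7 and C9 to the all-trans arrangement of the target, which is expected to be the thermodynamic one.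

**Compound list**
1 | dimethyl (E)-pent-2-enedioate (dimethyl glutaconate) | COC(=O)C/C=C/C(=O)OC | starting material
2 | dimethyl 3-ethenylpentanedioate | COC(=O)CC(C=C)CC(=O)OC | intermediate
3 | 2-allyl-4,4,5,5-tetramethyl-1,3,2-dioxaborolane (allylboronic acid pinacol ester) | C=CCB1OC(C)(C)C(C)(C)O1 | starting material
4 | dimethyl 3-[(E)-3-(4,4,5,5-tetramethyl-1,3,2-dioxaborolan-2-yl)prop-1-enyl]pentanedioate | COC(=O)CC(CC(=O)OC)/C=C/CB1OC(C)(C)C(C)(C)O1 | intermediate
5 | (E)-cinnamaldehyde | O=C/C=C/c1ccccc1 | starting material
6 | (E)-but-1-en-3-ynylbenzene | C#C/C=C/c1ccccc1 | intermediate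
7 | [(1E,3E)-2-ethyl-4-phenylbuta-1,3-dienyl]copper | CCC(/C=C/c1ccccc1)=C\[Cu] | intermediate (not isolated)
8 | [(1E,3E)-3-ethyl-4-iodobuta-1,3-dienyl]benzene | CCC(/C=C/c1ccccc1)=C\I | intermediate
9 | pent-3-yn-2-one | CC#CC(C)=O | starting material
10 | dimethyl 3-[(3S,4S)-4-methyl-4-(pinacolboryloxy)hept-1-en-5-yn-3-yl]pentanedioate | COC(=O)CC(CC(=O)OC)[C@H](C=C)[C@](C)(OB1OC(C)(C)C(C)(C)O1)C#CC | intermediate (not isolated)
11 | dimethyl 3-[(3S,4S)-4-hydroxy-4-methylhept-1-en-5-yn-3-yl]pentanedioate | COC(=O)CC(CC(=O)OC)[C@H](C=C)[C@](C)(O)C#CC | intermediate (not isolated)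
12 | methyl 2-[(2S,3S,4R)-3-ethenyl-2-methyl-6-oxo-2-(prop-1-ynyl)oxan-4-yl]acetate (2-methyl cis to 3-ethenyl, 3-ethenyl trans to the 4-side chain) | O=C1C[C@@H](CC(=O)OC)[C@H](C=C)[C@@](C)(C#CC)O1 | intermediate
13 | methyl 2-[3-ethenyl-5-ethyl-2-methyl-6-oxo-2-(prop-1-ynyl)oxan-4-yl]butanoate, ring centres C3, C4, C5 as in 12, epimer mixture at C6 and C7 | O=C1C(CC)[C@@H](C(CC)C(=O)OC)[C@H](C=C)[C@@](C)(C#CC)O1 | intermediate
14 | as 13 with (Z)-2-(pinacolboryl)prop-1-enyl on C3 | O=C1C(CC)[C@@H](C(CC)C(=O)OC)[C@H](C=C)[C@@](C)(/C=C(\C)B2OC(C)(C)C(C)(C)O2)O1 | intermediate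
15 | as 13 with (1E,3E,5E)-4-ethyl-2-methyl-6-phenylhexa-1,3,5-trienyl on C3 | O=C1C(CC)[C@@H](C(CC)C(=O)OC)[C@H](C=C)[C@@](C)(/C=C(\C)/C=C(CC)/C=C/c2ccccc2)O1 | intermediate
16 | bis(trimethylsilyl ketene acetal) of 15 (lactone and side-chain ester) | C[Si](C)(C)OC1=C(CC)[C@@H](C(CC)=C(OC)O[Si](C)(C)C)[C@H](C=C)[C@@](C)(/C=C(\C)/C=C(CC)/C=C/c2ccccc2)O1 | intermediate (not isolated)
17 | trimethylsilyl ester of the rearranged acid, side-chain ester still as silyl ketene acetal | CCC(/C=C/c1ccccc1)=C\[C@@]1(C)C=C(C)[C@@H](C=C)[C@H](C(CC)=C(OC)O[Si](C)(C)C)[C@@]1(CC)C(=O)O[Si](C)(C)C | intermediate (not isolated)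
18 | cyclohexene acid: C1 methyl and C6 ethyl cis, C1 dienyl and C6 carboxyl cis, C5 side chain CH(Et)CO2Me cis to the C6 ethyl, C4 vinyl trans to the C5 side chain; C7 epimer mixture | CCC(/C=C/c1ccccc1)=C\[C@@]1(C)C=C(C)[C@@H](C=C)[C@H](C(CC)C(=O)OC)[C@@]1(CC)C(=O)O | intermediate
19 | cyclopropanol: as 18 with C8(OH) bonded to C7, C9 and a bridging CH2; trans ring fusion; C7, C8, C9 uncontrolled | CCC(/C=C/c1ccccc1)=C\[C@@]1(C)C=C(C)[C@@H]2[C@H](C(CC)C3(O)CC23)[C@@]1(CC)C(=O)O | intermediate
20 | target: 1,7-diethyl-6-[(1E,3E)-2-ethyl-4-phenylbuta-1,3-dienyl]-3,4,6-trimethyl-2-oxo-2,3,3a,6,7,7a-hexahydro-1H-indene-7-carboxylic acid, trans-fused, configuration as in the given SMILES | CCC(/C=C/c1ccccc1)=C\[C@@]1(C)C=C(C)[C@@H]2[C@H]([C@H](CC)C(=O)[C@H]2C)[C@@]1(CC)C(=O)O | target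

**Step count and risks**
Total: 11 steps. Longest linear sequence: 9 steps (1, 2, 5, 6, 7, 8, 9, 10, 11, from dimethyl glutaconate); steps 3 and 4 make the dienyl iodide separately.

Step 5 (asymmetric crotylboration). Diol-catalysed allylboration of an ynone with a functionalised γ-substituted pinacol boronate is an extension of the known scope. The facial sense of the diol on this substrate must be confirmed on the first run, and the diastereoselectivity depends on the propynyl group sitting axial. Fallback: setting out from 4 and 9, the allylboration is run without the chiral diol (neat, 60 °C). This keeps the closed chair and hence the relative configuration but gives the racemate, so the mirror-image borate ester F1 and the mirror-image hydroxy diester F2 form beside 10 and 11. Lactonisation as before gives 12 mixed with the mirror-image lactone F3, which is removed by preparative chromatography on a chiral stationary phase, and the route is rejoined at 12.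

Step 9 (ring-contracting Ireland–Claisen). Two fully substituted carbons are joined in a boat in which the C5 side chain and the C1 methyl point towards each other, so ionisation or elimination of the tertiary trienyl lactone may compete.

Step 10 (Kulinkovich cyclopropanation). The low-valent titanium reagent may also bind the conjugated phenyl diene, the substrate carries a free carboxylate, and the new ring must close trans-fused. Fallback: setting out from 18, LiOH hydrolysis gives the diacid F4, and the unhindered side-chain acid is converted selectively ((PhSe)2, Bu3P) into the Se-phenyl selenoester F5. Bu3SnH with azobisisobutyronitrile (benzene, 80 °C, high hydride concentration to suppress six-membered ring formation) then triggers 5-exo acyl radical cyclisation onto the vinyl group. Brief KOH treatment equilibrates the product to 20, where the route is rejoined.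

**Further compounds**
F1 | step 5 | enantiomer of borate ester 10 | COC(=O)CC(CC(=O)OC)[C@@H](C=C)[C@@](C)(OB1OC(C)(C)C(C)(C)O1)C#CC
F2 | step 5 | enantiomer of hydroxy diester 11 | COC(=O)CC(CC(=O)OC)[C@@H](C=C)[C@@](C)(O)C#CC
F3 | step 5 | enantiomer of lactone 12 | O=C1C[C@H](CC(=O)OC)[C@@H](C=C)[C@](C)(C#CC)O1
F4 | step 10 | diacid from 18 (side-chain CO2H) | CCC(/C=C/c1ccccc1)=C\[C@@]1(C)C=C(C)[C@@H](C=C)[C@H](C(CC)C(=O)O)[C@@]1(CC)C(=O)O
F5 | step 10 | Se-phenyl selenoester of the side-chain acid | CCC(/C=C/c1ccccc1)=C\[C@@]1(C)C=C(C)[C@@H](C=C)[C@H](C(CC)C(=O)[Se]c2ccccc2)[C@@]1(CC)C(=O)O
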